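(The rate constants were drawn at random within sensible limits; the rest is arithmetic.)

Reading the constants by themselves misleads here: second substrate meets coupling partner with a constant 8.20 times the one it has with starting material, yet cross product need not be a minor outlet.

in all of them: gas 0.070 mM (held); time 30 s
- spring: starting material 0.0010 M; second substrate 0.200 mM (fed, over 12 s); all else is in the flask from the start; the feed brings no volume worth counting
- autumn: starting material 0.0010 M; second substrate 0.200 mM; everything together at the start
- dusk: starting material 0.0010 M (in portions, 2, over 12 s); second substrate 0.200 mM; first portion at the start, last at 12 s
- dawn: starting material 0.0010 M (fed, over 12 s); second substrate 0.200 mM; all else is in the flask from the start; the feed brings no volume worth counting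

    second substrate + coupling partner → second product (k1 = 3410 M⁻¹ s⁻¹)
    starting material + coupling partner → target (k2 = 1530 M⁻¹ s⁻¹)
    gas ⇌ coupling partner, rate k3*(csat - [coupling partner]) (k3 = 6.23 s⁻¹, csat = 0.070 mM)
    starting material + second substrate → cross product (k4 = 416 M⁻¹ s⁻¹)
    2 starting material → self-condensation product (k5 = 93.7 M⁻¹ s⁻¹)

- a species is counted by the starting material in it: one self-condensation product counts as two
- a step written with two of one species runs at k times the square of its concentration and takes two of it each time
- at the start none of coupling partner is dissolved
- run time (spring): 30 s

* the flask that comes out highest in amount of cross product, in percent of the starting material charged; "all alike" if 1.5 percentage points covers them all (spring / autumn / dusk / dawn / all alike)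
* amount of cross product at the end, in percent of the starting material charged, spring
* amount of cross product at the end, in percent of the starting material charged, autumn
* amount of cross product at the end, in percent of the starting material charged, dusk
* amount of cross product at the end, in percent of the starting material charged, dawn

I turn the constants into times at the charged amounts, with starting material at its whole charge and coupling partner at saturation:

- lifetime of second substrate against starting material: 2.40 s
- lifetime of second substrate against coupling partner: 4.19 s
- first half-life of starting material by self-condensation: 5.34 s
- lifetime of starting material against coupling partner: 9.34 s
- dosing time: 12 s

I assume saturation because gas refills the solution in 0.161 s, shorter than the first two lines.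

Those two lines are a contest for second substrate. I name the rate at which the whole charge of starting material takes second substrate, over the rate at which saturated coupling partner takes it, the split, 1.74. It is a ratio of rates at the charged amounts, not a ratio of constants, and it scales with the fraction of the charge present. Cross product then receives split/(split + one) of second substrate, here 63.5%.

The third and fourth lines are longer than the first, so in autumn I hold the fraction at one. Second substrate is 20.0% of the starting charge, so I reckon 12.7% of cross product for autumn.

In dusk the first portion is half the charge, and the lifetime of second substrate against that portion and coupling partner together is 2.24 s, shorter than the wait for the last portion, so I reckon with the first portion by itself. That gives 9.31%.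

In spring and dawn the dosing time exceeds the first line, so the fraction keeps moving. There I commit only to a rank below dusk.

The forecast names autumn, with 11.6% for autumn, 7.9% for dusk, 5.8% for spring and 4.9% for dawn, on the ground that “Any dosing keeps the two apart in time”.

The simulation puts autumn highest, with 11.4% for autumn, 7.83% for dusk, 5.74% for spring and 5.03% for dawn.

In autumn, cross product ends with 56.9% of the spent second substrate against my 63.5%, and cross product over second product stands at 1.32 against the split of 1.74. The split contains no second substrate, so I carry it unchanged to the neighbour flask, autumn with 3.4 × 10⁻⁴ M of second substrate, where 63.5% of that charge is 21.6% of the starting charge, and that neighbour ends with 19.0% of cross product.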